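**Retrosynthetic overview**

- The C3–O and C6–O bonds, the C3 and C6 stereocentres and the position of the C4=C5 alkene all come from one [4+2] addition of singlet oxygen across a cyclohexa-1,3-diene, followed by O–O reduction in the same flask. The diene already carries the C1 carbinol (free OH), the C2 acetate and the C7 benzoate.
- C1 relays its configuration to C3 and C6: the free tertiary C1–OH sits on the face that must be attacked, the C2–OAc and the C7H2OBz group block the other face.
- The diene comes from a 4,5-dibromide by double dehydrobromination. The trans C1–OH/C2–O pair comes from a C1–C2 epoxide opened at the tertiary C1 with inversion by the neighbouring C7 benzoate.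
- The epoxide is the only stereo element set by catalysis: Sharpless epoxidation of (cyclohexa-1,4-dienyl)methanol.
- The carbocycle is the only ring formed (Diels–Alder of butadiene with methyl propiolate). The last two steps tell the two new allylic hydroxyls apart (C3 acetate, C6 benzoate).

Key step: step 9

Remark: ring carbons are numbered as in the natural product (C1 quaternary carbinol, C2 CH–OAc, C3 allylic CH–OAc, C4=C5, C6 CH–OBz, C7 the CH2OBz carbon); the bromination is assumed to give both trans-dibromide diastereomers, of which one is drawn for 7, 8, 9 and 10, since both converge at diene 11.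

**Step 1**
Reactants: 1 buta-1,3-diene; 2 methyl propiolate
Product: 3 methyl cyclohexa-1,4-diene-1-carboxylate
Conditions: toluene, hydroquinone (cat.), sealed tube, 110 °C
Reagents that add atoms: none
Why: Thermal Diels–Alder reaction of an electron-poor alkyne with butadiene gives the 1,4-cyclohexadiene directly; no stereocentre is formed.

**Step 2**
Reactants: 3 methyl cyclohexa-1,4-diene-1-carboxylate
Product: 4 (cyclohexa-1,4-dien-1-yl)methanol
Conditions: DIBAL-H (2.2 equiv), CH2Cl2, −78 → 0 °C; aq. Rochelle salt
Reagents that add atoms: none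
Why: Hydride reduction of the conjugated ester with DIBAL-H is 1,2-selective at low temperature and leaves the skipped diene untouched.

**Step 3**
Reactants: 4 (cyclohexa-1,4-dien-1-yl)methanol
Product: 5 [(1S,6S)-7-oxabicyclo[4.1.0]hept-3-en-1-yl]methanol
Conditions: Ti(OiPr)4 (10 mol %), L-(+)-diethyl tartrate (12 mol %), t-BuOOH (anhydrous), 4 Å MS, CH2Cl2, −20 °C
Reagents that add atoms: tert-butyl hydroperoxide, CC(C)(C)OO
Why: Sharpless asymmetric epoxidation oxidises only the allylic (trisubstituted) alkene, and with L-(+)-tartrate should give the (S)-configured carbinol-bearing epoxide carbon as for other 2,3-disubstituted allylic alcohols; this fixes C2 and the centre C1 that is inverted in step 6.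

**Step 4**
Reactants: 5 [(1S,6S)-7-oxabicyclo[4.1.0]hept-3-en-1-yl]methanol
Product: 6 [(1S,6S)-7-oxabicyclo[4.1.0]hept-3-en-1-yl]methyl benzoate
Conditions: BzCl, pyridine, CH2Cl2, 0 °C
Reagents that add atoms: benzoyl chloride, O=C(Cl)c1ccccc1
Why: Acylation of the primary alcohol under basic conditions spares the epoxide and installs the C7 benzoate of the target, which also serves as the neighbouring group in step 6.

**Step 5**
Reactants: 6 [(1S,6S)-7-oxabicyclo[4.1.0]hept-3-en-1-yl]methyl benzoate
Product: 7 [(1S,3R,4R,6S)-3,4-dibromo-7-oxabicyclo[4.1.0]heptan-1-yl]methyl benzoate (trans-dibromide at C4/C5 of the target skeleton)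
Conditions: Br2 (1.05 equiv), CH2Cl2, −78 °C
Reagents that add atoms: bromine, BrBr
Why: Electrophilic anti addition of bromine to the isolated cis-alkene masks the future diene, and the epoxide and ester are inert at this temperature.

**Step 6**
Reactants: 7 [(1S,3R,4R,6S)-3,4-dibromo-7-oxabicyclo[4.1.0]heptan-1-yl]methyl benzoate
Product: 9 [(1R,2S,4R,5R)-4,5-dibromo-1,2-dihydroxycyclohexyl]methyl benzoate, via dioxolan-2-ylium perchlorate 8 (not isolated)
Conditions: HClO4 (aq., 10 mol %), THF/H2O (4:1), 0 °C → rt
Reagents that add atoms: water, O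
Why: Acid-catalysed epoxide opening with neighbouring-group participation: the benzoate carbonyl attacks the protonated epoxide at the tertiary C1 in a 5-exo mode with inversion to give the 2-phenyl-1,3-dioxolan-2-ylium ion 8, and its hydrolysis under equilibrating acid should leave the benzoyl group on the primary O7, so that the new C1–OH is trans to the untouched C2–OH.

**Step 7**
Reactants: 9 [(1R,2S,4R,5R)-4,5-dibromo-1,2-dihydroxycyclohexyl]methyl benzoate
Product: 10 [(1R,2S,4R,5R)-2-acetoxy-4,5-dibromo-1-hydroxycyclohexyl]methyl benzoate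
Conditions: Ac2O (1.2 equiv), pyridine, DMAP (5 mol %), CH2Cl2, 0 °C
Reagents that add atoms: acetic anhydride, CC(=O)OC(C)=O
Why: DMAP-catalysed acetylation takes the secondary C2–OH while the tertiary C1–OH is too hindered to react; the acetate also stops O2 from directing in the key step.

**Step 8**
Reactants: 10 [(1R,2S,4R,5R)-2-acetoxy-4,5-dibromo-1-hydroxycyclohexyl]methyl benzoate
Product: 11 [(1R,6S)-6-acetoxy-1-hydroxycyclohexa-2,4-dien-1-yl]methyl benzoate (diene C3=C4–C5=C6 in target numbering)
Conditions: DBU (3 equiv), THF, 0 → 40 °C; neutral work-up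
Reagents that add atoms: none
Why: Two successive anti E2 eliminations of HBr toward C3–H and C6–H with a non-nucleophilic amidine base give the conjugated diene, the standard entry to 5,6-dioxygenated cyclohexa-1,3-dienes; C1 and C2 are not touched.

**Step 9**
Reactants: 11 [(1R,6S)-6-acetoxy-1-hydroxycyclohexa-2,4-dien-1-yl]methyl benzoate
Product: 13 [(1S,2S,3R,6S)-2-acetoxy-1,3,6-trihydroxycyclohex-4-en-1-yl]methyl benzoate, via endoperoxide 12 (not isolated)
Conditions: O2, tetraphenylporphyrin (1 mol %), hν (visible), CH2Cl2, −20 °C; then thiourea (2 equiv), MeOH, −20 °C → rt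
Reagents that add atoms: oxygen, O=O
Why: Sensitised singlet oxygen adds suprafacially across C3 and C6 of the cyclohexa-1,3-diene in a concerted [4+2] cycloaddition to give the 2,3-dioxabicyclo[2.2.2]octene 12, and thiourea then reduces only the O–O bond, so both new C–O bonds keep their configuration in the cis-1,4-diol. The closest known reaction type is the photooxygenation–thiourea reduction of 5,6-dioxygenated cyclohexa-1,3-dienes used for conduritols, together with the hydroxyl-directed singlet-oxygen cycloaddition of chiral dienols. The only ring closed is the six-membered 1,2-dioxene bridge, formed by cycloaddition with both C–O bonds on one face of the carbocycle, and it is opened again in the same flask. C3 and C6 are set together by substrate control from C1: the free tertiary C1–OH can hydrogen-bond to the incoming oxygen in the non-protic solvent and lies on the face opposite to the C2 acetate and the C7H2OBz group, so addition should occur cis to O1 and give the (3R,6S) configuration. The step needs π-facial selectivity and [4+2] over ene reactivity; the first rests on this agreement of directing and shielding groups (O2 is acetylated so that it cannot direct to the other face), the second on the s-cis ring diene, and the low temperature and neutral medium protect the aromatisation-prone dienol.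

**Step 10**
Reactants: 13 [(1S,2S,3R,6S)-2-acetoxy-1,3,6-trihydroxycyclohex-4-en-1-yl]methyl benzoate
Product: 14 [(1S,2S,3R,6S)-2,3-diacetoxy-1,6-dihydroxycyclohex-4-en-1-yl]methyl benzoate
Conditions: AcCl (1.05 equiv), 2,4,6-collidine, CH2Cl2, −78 → −40 °C
Reagents that add atoms: acetyl chloride, CC(Cl)=O
Why: Kinetically controlled acylation should select the C3–OH, which is flanked by two CH groups, over the C6–OH next to the fully substituted C1 and over the tertiary C1–OH.

**Step 11**
Reactants: 14 [(1S,2S,3R,6S)-2,3-diacetoxy-1,6-dihydroxycyclohex-4-en-1-yl]methyl benzoate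
Product: 15 [(1S,2S,3R,6S)-2,3-diacetoxy-6-benzoyloxy-1-hydroxycyclohex-4-en-1-yl]methyl benzoate
Conditions: BzCl (1.5 equiv), pyridine, DMAP (10 mol %), CH2Cl2, 0 °C → rt
Reagents that add atoms: benzoyl chloride, O=C(Cl)c1ccccc1
Why: DMAP-catalysed benzoylation takes the remaining secondary C6–OH while the tertiary C1–OH does not acylate at room temperature, which should give the target with all four stereocentres unchanged.

**Compound list**

1 | buta-1,3-diene | C=CC=C | starting material
2 | methyl propiolate | C#CC(=O)OC | starting material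
3 | methyl cyclohexa-1,4-diene-1-carboxylate | COC(=O)C1=CCC=CC1 | intermediate
4 | (cyclohexa-1,4-dien-1-yl)methanol | OCC1=CCC=CC1 | intermediate
5 | [(1S,6S)-7-oxabicyclo[4.1.0]hept-3-en-1-yl]methanol | C1C=CC[C@@]2(CO)O[C@@H]12 | intermediate
6 | [(1S,6S)-7-oxabicyclo[4.1.0]hept-3-en-1-yl]methyl benzoate | C1C=CC[C@@]2(COC(=O)c3ccccc3)O[C@@H]12 | intermediate
7 | [(1S,3R,4R,6S)-3,4-dibromo-7-oxabicyclo[4.1.0]heptan-1-yl]methyl benzoate | C1[C@@H](Br)[C@H](Br)C[C@@]2(COC(=O)c3ccccc3)O[C@@H]12 | intermediate
8 | spiro 2-phenyl-1,3-dioxolan-2-ylium perchlorate bridging O1 and O7 (C1 inverted, C2–OH free, 4,5-dibromide) | C1[C@@H](Br)[C@H](Br)C[C@@](O3)(C[O+]=C3c4ccccc4)[C@H]1O.[O-]Cl(=O)(=O)=O | intermediate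
9 | [(1R,2S,4R,5R)-4,5-dibromo-1,2-dihydroxycyclohexyl]methyl benzoate | C1[C@@H](Br)[C@H](Br)C[C@@](O)(COC(=O)c2ccccc2)[C@H]1O | intermediate
10 | [(1R,2S,4R,5R)-2-acetoxy-4,5-dibromo-1-hydroxycyclohexyl]methyl benzoate | C1[C@@H](Br)[C@H](Br)C[C@@](O)(COC(=O)c2ccccc2)[C@H]1OC(C)=O | intermediate
11 | [(1R,6S)-6-acetoxy-1-hydroxycyclohexa-2,4-dien-1-yl]methyl benzoate | C1=CC=C[C@@](O)(COC(=O)c2ccccc2)[C@H]1OC(C)=O | intermediate
12 | [(1S,4R,7R,8S)-8-acetoxy-7-hydroxy-2,3-dioxabicyclo[2.2.2]oct-5-en-7-yl]methyl benzoate (C3–O–O–C6 bridge cis to the C1 hydroxyl) | O1O[C@@H]2C=C[C@H]1[C@@](O)(COC(=O)c3ccccc3)[C@H]2OC(C)=O | intermediate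
13 | [(1S,2S,3R,6S)-2-acetoxy-1,3,6-trihydroxycyclohex-4-en-1-yl]methyl benzoate | O[C@@H]1C=C[C@H](O)[C@@](O)(COC(=O)c2ccccc2)[C@H]1OC(C)=O | intermediate
14 | [(1S,2S,3R,6S)-2,3-diacetoxy-1,6-dihydroxycyclohex-4-en-1-yl]methyl benzoate | CC(=O)O[C@@H]1C=C[C@H](O)[C@@](O)(COC(=O)c2ccccc2)[C@H]1OC(C)=O | intermediate
15 | [(1S,2S,3R,6S)-2,3-diacetoxy-6-benzoyloxy-1-hydroxycyclohex-4-en-1-yl]methyl benzoate | CC(=O)O[C@@H]1C=C[C@H](OC(=O)c2ccccc2)[C@@](O)(COC(=O)c2ccccc2)[C@H]1OC(C)=O | target

**Step count and risks**

Total step count: 11. Longest linear sequence: 11 steps (from buta-1,3-diene and methyl propiolate).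

Steps most likely to fail:

Step 10. The acetylation may fail to distinguish the two allylic hydroxyls, with competing acylation at O6 or diacetylation. The fallback replaces steric differentiation by temporary protection of the only 1,2-diol. It sets out from 13, which is condensed with phenylboronic acid (toluene, 4 Å MS, rt) to give the cyclic phenylboronate of the cis C1/C6 diol F1. The remaining C3–OH is acetylated (Ac2O, pyridine) to give the boronate acetate F2. Transesterification of the boronate with pinacol then releases the diol, and the sequence comes back to the route at 14.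

Step 9. The cycloaddition may show poor facial selectivity, or an ene reaction or dehydrative aromatisation of the dienol may compete. The fallback installs the two oxygens one at a time and sets out from 11. Hydroxyl-directed epoxidation (VO(acac)2, t-BuOOH, CH2Cl2) of the C5=C6 alkene, which is allylic to the C1–OH, should give the vinyl epoxide with the oxygen cis to O1 F3. Palladium(0)-catalysed 1,4-addition of acetic acid (Pd(PPh3)4, AcOH, THF) then ionises the epoxide with inversion and delivers acetate to C3 anti to palladium, so that the C3 acetate is cis to the C6–OH. This comes back to the route at 14.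

Step 6. Regiocontrol in the epoxide opening may be lost (attack at C2, or collapse of an open tertiary cation), which would erode enantiomeric and diastereomeric purity, and the benzoyl group may not return fully to O7. The fallback delivers O1 from a carbonate tether and adds the benzoate afterwards. It sets out from 5, which is converted (Boc2O, DMAP) into the tert-butyl carbonate F4 and brominated (Br2, CH2Cl2, −78 °C) to the trans-dibromide F5. BF3·OEt2 (CH2Cl2, −40 °C) then triggers 5-exo attack of the carbonate carbonyl at C1 with inversion and loss of the tert-butyl group, giving the spiro cyclic carbonate with free C2–OH F6. Methanolysis (K2CO3, MeOH, 0 °C) gives the triol F7, and selective benzoylation of the primary hydroxyl (BzCl, collidine, −40 °C) comes back to the route at 9.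

**Further compounds**

F1 | step 10 | cyclic phenylboronate of 13 across O1 and O6 (2-phenyl-1,3,2-dioxaborolane cis-fused at C1/C6, C3–OH free) | O[C@@H]1C=C[C@@H]2OB(c3ccccc3)O[C@]2(COC(=O)c3ccccc3)[C@H]1OC(C)=O
F2 | step 10 | 3-O-acetate of boronate F1 | CC(=O)O[C@@H]1C=C[C@@H]2OB(c3ccccc3)O[C@]2(COC(=O)c3ccccc3)[C@H]1OC(C)=O
F3 | step 9 | [2-acetoxy-5,6-epoxy-1-hydroxycyclohex-3-en-1-yl]methyl benzoate (target numbering), epoxide oxygen cis to the C1 hydroxyl | C1=C[C@@H]2O[C@@H]2[C@@](O)(COC(=O)c3ccccc3)[C@H]1OC(C)=O
F4 | step 6 | tert-butyl [(1S,6S)-7-oxabicyclo[4.1.0]hept-3-en-1-yl]methyl carbonate | C1C=CC[C@@]2(COC(=O)OC(C)(C)C)O[C@@H]12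
F5 | step 6 | tert-butyl [(1S,3R,4R,6S)-3,4-dibromo-7-oxabicyclo[4.1.0]heptan-1-yl]methyl carbonate | C1[C@@H](Br)[C@H](Br)C[C@@]2(COC(=O)OC(C)(C)C)O[C@@H]12
F6 | step 6 | spiro 1,3-dioxolan-2-one bridging O1 and O7 of the 4,5-dibromocyclohexane, C2–OH free and trans to O1 | C1[C@@H](Br)[C@H](Br)C[C@@](O3)(COC3=O)[C@H]1O
F7 | step 6 | (1R,2S,4R,5R)-4,5-dibromo-1-(hydroxymethyl)cyclohexane-1,2-diol | C1[C@@H](Br)[C@H](Br)C[C@@](O)(CO)[C@H]1O
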